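Ring B is an aryl ketone whose acyl-bearing carbon B1 lies between two oxygenated carbons, B2 and B6. Everything rests on cutting the B1–C(=O) bond and the adjacent B2–O bond at once, which leads back to 3,5-dimethoxybenzyne and (R)-2-methylbutanoic acid. In the forward sense one operation plants the chiral acyl group and its chelating phenol side by side, with the stereocentre bought rather than made. The aryne precursor is silyl triflate 8, whose SiMe3 group sits between OTf and OMe; it comes from symmetrical 3,5-dimethoxyphenol. Chelation-guided demethylation at B6, aminomethylation at B3 and ortho-quinone methide capture by C3 of ring A pyranone 19 finish the target.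

Key step: step 4

Locants: in ring B (benzene), B1 carries the acyl group, B2 and B6 carry OH, B3 carries the bridge, B4 carries OMe and B5 is C–H. In ring A (2-pyranone), the atoms are O1, C2 (lactone C=O), C3 (bridge), C4 (OH), C5 (CH3) and C6 (ethyl).

Assumption: the side-chain stereocentre of the target reads as R (C=O > ethyl > methyl > H). The same priority order holds in acid 9 and in every intermediate, so an untouched centre stays R throughout. Acid 9 is taken as purchasable in high enantiomeric purity.

Design remark: both aryne ethers are kept as methyl. Symmetrical 1 then has only one kind of carbamate-flanked lithiation site, and symmetrical 13 has only one kind of aromatic C–H. Regiochemistry is therefore a question only in step 4.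

Step 1
Reactants: 1 3,5-dimethoxyphenol
Product: 2 3,5-dimethoxyphenyl N-isopropylcarbamate
Conditions: i-PrNCO (1.5 equiv), Et3N (0.2 equiv), CH2Cl2, rt
Reagents that add atoms: isopropyl isocyanate, CC(C)N=C=O
Why: Base-catalysed addition of the phenol O–H across the isocyanate (carbamoylation) installs a strong ortho-directing group in a form that can later be removed by mild E1cB cleavage.

Step 2
Reactants: 2 3,5-dimethoxyphenyl N-isopropylcarbamate
Product: 6 3,5-dimethoxy-2-(trimethylsilyl)phenyl N-isopropylcarbamate, via N-silyl carbamate 3 (not isolated), via aryllithium 4 (not isolated), via bis-silyl carbamate 5 (not isolated)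
Conditions: TBSOTf, TMEDA, Et2O, 0 °C to rt; n-BuLi, TMEDA, −78 °C; TMSCl, −78 °C to rt; sat. aq NaHSO4, 0 °C
Reagents that add atoms: chlorotrimethylsilane, C[Si](C)(C)Cl; tert-butyldimethylsilyl triflate, CC(C)(C)[Si](C)(C)OS(=O)(=O)C(F)(F)F (its silyl group is carried only by 3, 4 and 5)
Why: In this directed ortho-metalation, transient N-silylation masks the N–H, the carbamate and the meta-related OMe jointly steer n-BuLi to the carbon between them (the site between the two OMe groups lacks the stronger director), TMSCl traps the aryllithium, and the brief mildly acidic work-up hydrolyses only the labile N–Si bond.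

Step 3
Reactants: 6 3,5-dimethoxy-2-(trimethylsilyl)phenyl N-isopropylcarbamate
Product: 8 3,5-dimethoxy-2-(trimethylsilyl)phenyl trifluoromethanesulfonate, via silyl phenol 7 (not isolated)
Conditions: DBU, Et2NH, MeCN, 40 °C; then PhNTf2, rt
Reagents that add atoms: N-phenylbis(trifluoromethanesulfonimide), O=S(=O)(N(c1ccccc1)S(=O)(=O)C(F)(F)F)C(F)(F)F
Why: E1cB fragmentation of the secondary carbamate releases the phenoxide of 7 and an isocyanate that Et2NH scavenges as a urea, and O-triflation in the same basic pot spares the acid-sensitive, electron-rich aryl–Si bond an isolation.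

Step 4
Reactants: 8 3,5-dimethoxy-2-(trimethylsilyl)phenyl trifluoromethanesulfonate; 9 (R)-2-methylbutanoic acid
Product: 12 (2R)-1-(2-hydroxy-4,6-dimethoxyphenyl)-2-methylbutan-1-one, via aryne 10 (not isolated), via aryl anion 11 (not isolated)
Conditions: 8 (1.5 equiv), dry CsF (4 equiv), THF (0.02 M), 125 °C, sealed tube
Reagents that add atoms: none
Why: Fluoride attacks the silicon of 8 and triflate departs to give aryne 10, and the carboxylate of 9 adds through oxygen to the aryne carbon that carried OTf, because the flanking OMe distorts the aryne so that this remote terminus is the more electrophilic one and the charge develops on the carbon next to the σ-withdrawing OMe (aryl anion 11). Anion 11 attacks its own ester carbonyl through a four-membered transition state and the acyl group moves from O to C, an anionic Fries-type shift that ends at the phenoxide of 12 with the new ketone between two oxygenated carbons. The closest known reaction type is this very one, the CsF-induced formal insertion of arynes into the C–O bond of carboxylic acids to give ortho-hydroxyaryl ketones, which with 3-alkoxyarynes gives the 2-hydroxy-6-alkoxy isomer. No ring is closed and no stereocentre is created; the R centre comes from 9, takes no part in bond making, and is poorly enolisable because 9 reacts as a carboxylate and 12 rests as a chelated phenoxide conjugated with its ketone. Besides regiochemistry, the step needs the acyl shift to outrun protonation of 11, which would stop at the aryl ester; high dilution, a non-acidic solvent, excess dry CsF to bind HF and high temperature all favour the unimolecular shift.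

Step 5
Reactants: 12 (2R)-1-(2-hydroxy-4,6-dimethoxyphenyl)-2-methylbutan-1-one
Product: 13 (2R)-1-(2,6-dihydroxy-4-methoxyphenyl)-2-methylbutan-1-one
Conditions: BCl3 (3 equiv), CH2Cl2, −78 °C to rt; then H2O
Reagents that add atoms: none
Why: In this chelation-controlled Lewis acid ether cleavage, boron anchored on the ketone oxygen reaches only the flanking OMe at B6 and delivers chloride to its methyl group, the remote B4 OMe has no such anchor, and the base-free medium leaves the α-stereocentre alone.

Step 6
Reactants: 13 (2R)-1-(2,6-dihydroxy-4-methoxyphenyl)-2-methylbutan-1-one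
Product: 14 (2R)-1-{3-[(dimethylamino)methyl]-2,6-dihydroxy-4-methoxyphenyl}-2-methylbutan-1-one
Conditions: CH2=NMe2+ I− (1.0 equiv), CH2Cl2, 0 °C to rt; sat. aq NaHCO3
Reagents that add atoms: N,N-dimethylmethyleneiminium iodide (Eschenmoser's salt), C=[N+](C)C.[I-]
Why: In this Mannich-type aromatic aminomethylation with a preformed iminium salt, B3 and B5 of symmetrical 13 are equivalent and activated by three oxygen donors, and the first substitution gives a deactivated, poorly soluble ammonium iodide, which should hold the reaction at one CH2NMe2 group.

Step 7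
Reactants: 15 pentan-3-one
Product: 16 3-(trimethylsilyloxy)pent-2-ene (E/Z mixture)
Conditions: TMSOTf, Et3N, CH2Cl2, 0 °C to rt
Reagents that add atoms: trimethylsilyl triflate, C[Si](C)(C)OS(=O)(=O)C(F)(F)F
Why: Soft enolisation and O-silylation (silyl enol ether formation) of a symmetrical ketone can give only one regioisomer, and the alkene geometry is irrelevant because it vanishes in the pyranone.

Step 8
Reactants: 16 3-(trimethylsilyloxy)pent-2-ene; 17 malonyl dichloride
Product: 19 6-ethyl-4-hydroxy-5-methyl-2H-pyran-2-one, via diketo acid chloride 18 (not isolated)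
Conditions: Et2O, −78 °C to rt
Reagents that add atoms: none
Why: In this formal [3+3] cyclocondensation of a silyl enol ether with malonyl dichloride (Effenberger-type pyranone synthesis), C-acylation at the nucleophilic alkene carbon gives 18, whose enolised ethyl ketone oxygen closes onto the second acid chloride to give the stabilised 4-hydroxy-2-pyranone.

Step 9
Reactants: 14 (2R)-1-{3-[(dimethylamino)methyl]-2,6-dihydroxy-4-methoxyphenyl}-2-methylbutan-1-one; 19 6-ethyl-4-hydroxy-5-methyl-2H-pyran-2-one
Product: 21 6-ethyl-4-hydroxy-3-({2,4-dihydroxy-6-methoxy-3-[(2R)-2-methylbutanoyl]phenyl}methyl)-5-methyl-2H-pyran-2-one, via quinone methide 20 (not isolated)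
Conditions: 19 (1.5 equiv), 1,4-dioxane, 90 °C, N2 stream
Reagents that add atoms: none
Why: Thermal loss of Me2NH from the ortho-hydroxybenzylamine gives ortho-quinone methide 20, which takes up the acidic pyranone at its only nucleophilic carbon C3 in a Michael addition that restores the aromaticity of ring B, a known way to alkylate cyclic 1,3-dicarbonyl compounds with phenolic Mannich bases, while the stereocentre sits next to a doubly chelated, poorly enolisable ketone.

Compound list
1 | 3,5-dimethoxyphenol | COc1cc(O)cc(OC)c1 | starting material
2 | 3,5-dimethoxyphenyl N-isopropylcarbamate | COc1cc(OC)cc(OC(=O)NC(C)C)c1 | intermediate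
3 | 3,5-dimethoxyphenyl N-(tert-butyldimethylsilyl)-N-isopropylcarbamate (not isolated) | COc1cc(OC)cc(OC(=O)N(C(C)C)[Si](C)(C)C(C)(C)C)c1 | intermediate
4 | 2-lithio-3,5-dimethoxyphenyl N-(tert-butyldimethylsilyl)-N-isopropylcarbamate (not isolated) | COc1cc(OC)c([Li])c(OC(=O)N(C(C)C)[Si](C)(C)C(C)(C)C)c1 | intermediate
5 | 3,5-dimethoxy-2-(trimethylsilyl)phenyl N-(tert-butyldimethylsilyl)-N-isopropylcarbamate (not isolated) | COc1cc(OC)c([Si](C)(C)C)c(OC(=O)N(C(C)C)[Si](C)(C)C(C)(C)C)c1 | intermediate
6 | 3,5-dimethoxy-2-(trimethylsilyl)phenyl N-isopropylcarbamate | COc1cc(OC)c([Si](C)(C)C)c(OC(=O)NC(C)C)c1 | intermediate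
7 | 3,5-dimethoxy-2-(trimethylsilyl)phenol (present as its DBU-H+ phenoxide, not isolated) | COc1cc(O)c([Si](C)(C)C)c(OC)c1 | intermediate
8 | 3,5-dimethoxy-2-(trimethylsilyl)phenyl trifluoromethanesulfonate | COc1cc(OC)c([Si](C)(C)C)c(OS(=O)(=O)C(F)(F)F)c1 | intermediate
9 | (R)-2-methylbutanoic acid | CC[C@@H](C)C(=O)O | starting material
10 | 3,5-dimethoxybenzyne (1,2-didehydro-3,5-dimethoxybenzene, not isolated) | COC1=CC(OC)=CC#C1 | intermediate
11 | 2-cesio-3,5-dimethoxyphenyl (2R)-2-methylbutanoate (aryl anion between O-acyl and OMe, not isolated) | CC[C@@H](C)C(=O)Oc1cc(OC)cc(OC)[c-]1.[Cs+] | intermediate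
12 | (2R)-1-(2-hydroxy-4,6-dimethoxyphenyl)-2-methylbutan-1-one | COc1cc(O)c(C(=O)[C@H](C)CC)c(OC)c1 | intermediate
13 | (2R)-1-(2,6-dihydroxy-4-methoxyphenyl)-2-methylbutan-1-one | COc1cc(O)c(C(=O)[C@H](C)CC)c(O)c1 | intermediate
14 | (2R)-1-{3-[(dimethylamino)methyl]-2,6-dihydroxy-4-methoxyphenyl}-2-methylbutan-1-one | COc1cc(O)c(C(=O)[C@H](C)CC)c(O)c1CN(C)C | intermediate
15 | pentan-3-one | CCC(=O)CC | starting material
16 | 3-(trimethylsilyloxy)pent-2-ene (E/Z mixture) | CC=C(CC)O[Si](C)(C)C | intermediate
17 | malonyl dichloride | O=C(Cl)CC(=O)Cl | starting material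
18 | 4-methyl-3,5-dioxoheptanoyl chloride (racemic, not isolated) | CCC(=O)C(C)C(=O)CC(=O)Cl | intermediate
19 | 6-ethyl-4-hydroxy-5-methyl-2H-pyran-2-one | CCc1oc(=O)cc(O)c1C | intermediate
20 | 3-hydroxy-5-methoxy-6-methylidene-2-[(2R)-2-methylbutanoyl]cyclohexa-2,4-dien-1-one (not isolated) | COC1=CC(O)=C(C(=O)[C@H](C)CC)C(=O)C1=C | intermediate
21 | 6-ethyl-4-hydroxy-3-({2,4-dihydroxy-6-methoxy-3-[(2R)-2-methylbutanoyl]phenyl}methyl)-5-methyl-2H-pyran-2-one | CCc1oc(=O)c(Cc2c(OC)cc(O)c(C(=O)[C@H](C)CC)c2O)c(O)c1C | target

Total step count: 9. Longest linear sequence: 7 (steps 1–6 and 9). Steps 7 and 8 form the two-step side branch to ring A.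

Steps most likely to fail

1. Step 4. Several things may go wrong:
- Protonation of the aryl anion may outrun the four-centre acyl shift, which the α-branched acyl group slows, so that the reaction stalls at simple O-arylation.
- Excess aryne may arylate the product phenoxide.
- Long heating with basic fluoride may erode the enantiomeric purity, which should be checked by chiral HPLC at 12.

The fallback sets out from 1 and 9 and comes back at 12. It reaches the same kind of aryl anion at low temperature without an aryne. NBS bromination of 1 (CH2Cl2, −78 to 0 °C), followed by separation from the 4-bromo isomer, should give 2-bromo-3,5-dimethoxyphenol F1. Steglich esterification of F1 with 9 (DCC, cat. DMAP, CH2Cl2) gives 2-bromo-3,5-dimethoxyphenyl (2R)-2-methylbutanoate F2. Bromine–lithium exchange with s-BuLi (THF/Et2O, −95 °C) gives 2-lithio-3,5-dimethoxyphenyl (2R)-2-methylbutanoate F3. This undergoes the halogen–metal-exchange-induced anionic Fries rearrangement on warming and gives 12 after a dilute HCl quench.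

2. Step 9. The one-carbon unit may be passed back and forth between the phenolic partners by reversible retro-Michael cleavage, which would scramble the product to symmetric dimers. The quinone methide may also add to the free B5 position of material already coupled, leading to oligomerisation.

The fallback sets out from 13, uses 19, and comes back at 21. Vilsmeier–Haack formylation of 13 (POCl3, DMF, EtOAc, 0 °C to rt, then water) is self-limiting because the formyl group deactivates the ring. It should give 2,4-dihydroxy-6-methoxy-3-[(2R)-2-methylbutanoyl]benzaldehyde F4. L-Proline-catalysed Knoevenagel condensation of F4 with 19 in the presence of Hantzsch ester (EtOH or CH2Cl2, rt to 40 °C) forms 3-arylmethylidene-6-ethyl-5-methylpyran-2,4-dione F5. Hydride transfer reduces F5 in situ to 21 (three-component reductive alkylation). The bridge carbon is bound to ring B from the start and never exists as a free electrophile, so it cannot be handed on.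

3. Step 6. A second aminomethylation may occur at the remaining free ring position. Amine may also be lost prematurely during the basic work-up, followed by self-condensation.

The fallback sets out from 19 and 13 and comes back at 21, bypassing 14. It moves the leaving group to ring A, which has only one nucleophilic carbon. Treatment of 19 with Eschenmoser's salt and Et3N (CH2Cl2, 0 °C) should give 3-[(dimethylamino)methyl]-6-ethyl-4-hydroxy-5-methyl-2H-pyran-2-one F6. Heating F6 with excess 13 in 1,4-dioxane releases Me2NH and 6-ethyl-5-methyl-3-methylidenepyran-2,4-dione F7. B3 of 13 captures F7 in a Friedel–Crafts-type conjugate addition, and surplus 13 is recovered.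

Further compounds
F1 | step 4 | 2-bromo-3,5-dimethoxyphenol | COc1cc(O)c(Br)c(OC)c1
F2 | step 4 | 2-bromo-3,5-dimethoxyphenyl (2R)-2-methylbutanoate | CC[C@@H](C)C(=O)Oc1cc(OC)cc(OC)c1Br
F3 | step 4 | 2-lithio-3,5-dimethoxyphenyl (2R)-2-methylbutanoate | CC[C@@H](C)C(=O)Oc1cc(OC)cc(OC)c1[Li]
F4 | step 9 | 2,4-dihydroxy-6-methoxy-3-[(2R)-2-methylbutanoyl]benzaldehyde | COc1cc(O)c(C(=O)[C@H](C)CC)c(O)c1C=O
F5 | step 9 | 3-({2,4-dihydroxy-6-methoxy-3-[(2R)-2-methylbutanoyl]phenyl}methylidene)-6-ethyl-5-methylpyran-2,4-dione (alkene geometry undefined) | CCC1=C(C)C(=O)C(=Cc2c(OC)cc(O)c(C(=O)[C@H](C)CC)c2O)C(=O)O1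
F6 | step 6 | 3-[(dimethylamino)methyl]-6-ethyl-4-hydroxy-5-methyl-2H-pyran-2-one | CCc1oc(=O)c(CN(C)C)c(O)c1C
F7 | step 6 | 6-ethyl-5-methyl-3-methylidenepyran-2,4-dione | CCC1=C(C)C(=O)C(=C)C(=O)O1
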